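## Retrosynthetic overview

- The pyran ring closes last, by ring-closing metathesis (RCM) of an o-vinylaryl tertiary allyl ether (C3=C4), followed by O-desilylation.
- The C2–O bond (R) comes from a Pd-catalysed asymmetric allylic etherification of a 2-vinylphenol with a (Z)-allylic methyl carbonate.
- The carbonate comes from a B-alkyl Suzuki coupling of a cyclohexenylethyl iodide with (Z)-3-iodobut-2-en-1-ol.
- The cyclohexene closes first, by RCM of an isopropenyl/prenyl diene whose two stereocentres come from an enantioselective Ireland–Claisen rearrangement of geranyl propanoate.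
- The arene comes from 1,2,3-trimethoxybenzene: dibromination, double hydroxylation, formylation, mono-silylation, methylenation.

Assumption: the antipode named for the chiral controller of step 1 (the (R,R)-bis-sulfonamide boron reagent) is taken to give the drawn configurations; if a pilot run shows the opposite sense, the mirror-image controller is used and nothing else changes. For step 15, the Trost ligand antipode that leads to the drawn configuration is assigned by a pilot run.

## Route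

Step 1
Reactants: 1 geranyl propanoate [(2E)-3,7-dimethylocta-2,6-dien-1-yl propanoate]
Product: 3 (2S,3S)-3-ethenyl-2,3,7-trimethyloct-6-enoic acid, via boron ketene acetal 2 (not isolated)
Conditions: N,N'-[(1R,2R)-1,2-diphenylethane-1,2-diyl]bis[3,5-bis(trifluoromethyl)benzenesulfonamide], BBr3, CH2Cl2, rt, evaporate; then 1, Et3N, toluene/hexane, −78 °C → 4 °C, 3 d; aq. HCl
Reagents that add atoms: none
Why: Enantioselective Ireland–Claisen rearrangement of the boron enolate: Et3N in toluene/hexane gives the enolate with methyl cis to the allylic oxygen, the chair transition state of the (E)-geranyl ester then sets the C2 and C3 methyls anti, and the chiral diazaborolidine selects the enolate face, fixing both centres as 2S,3S.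

Step 2
Reactants: 3 (2S,3S)-3-ethenyl-2,3,7-trimethyloct-6-enoic acid
Product: 6 (3S,4S)-3,4-dimethyl-4-(4-methylpent-3-en-1-yl)oxan-2-one, via bis-boryl adduct 4 (not isolated), via hydroxy acid 5 (not isolated)
Conditions: 9-BBN (2.5 equiv), THF, 0 °C → rt; NaOH, H2O2, 0 °C; then 1 M HCl, rt
Reagents that add atoms: hydrogen peroxide, OO
Why: Hydroboration–oxidation: 9-BBN adds anti-Markovnikov to the monosubstituted vinyl group only (the trisubstituted alkene is left), and acid closes the δ-hydroxy acid to the six-membered lactone without touching either stereocentre.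

Step 3
Reactants: 6 (3S,4S)-3,4-dimethyl-4-(4-methylpent-3-en-1-yl)oxan-2-one
Product: 7 (3S,4S)-4-(2-hydroxyethyl)-3,4,8-trimethylnon-7-en-2-one (in equilibrium with its cyclic hemiketal)
Conditions: MeLi (1.2 equiv), THF, −78 °C; aq. NH4Cl
Reagents that add atoms: methyllithium, [Li]C
Why: Mono-addition of an organolithium to a lactone: the lithium hemiketal is stable at −78 °C, so the methyl ketone forms without over-addition or α-epimerisation.

Step 4
Reactants: 7 (3S,4S)-4-(2-hydroxyethyl)-3,4,8-trimethylnon-7-en-2-one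
Product: 8 (3S,4R)-3,4,5-trimethyl-3-(4-methylpent-3-en-1-yl)hex-5-en-1-ol
Conditions: Ph3PCH3Br (3 equiv), KOt-Bu (2.9 equiv), THF, 0 °C → 50 °C
Reagents that add atoms: methyltriphenylphosphonium bromide, C[P+](c1ccccc1)(c1ccccc1)c1ccccc1.[Br-]
Why: Wittig methylenation through the open keto form turns the acetyl group into the isopropenyl group; the hindered α-centre is not touched (its label changes to R by priority only).

Step 5
Reactants: 8 (3S,4R)-3,4,5-trimethyl-3-(4-methylpent-3-en-1-yl)hex-5-en-1-ol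
Product: 9 2-[(1S,2S)-1,2,3-trimethylcyclohex-3-en-1-yl]ethan-1-ol
Conditions: second-generation Hoveyda–Grubbs catalyst (5 mol %), toluene, 80 °C, Ar sparge
Reagents that add atoms: none
Why: Ring-closing metathesis of the isopropenyl group with the prenyl-type alkene gives the trisubstituted cyclohexene with loss of isobutene, helped by the quaternary centre in the tether; no stereocentre is involved.

Step 6
Reactants: 9 2-[(1S,2S)-1,2,3-trimethylcyclohex-3-en-1-yl]ethan-1-ol
Product: 10 (1S,2S)-1-(2-iodoethyl)-1,2,3-trimethylcyclohex-3-ene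
Conditions: I2, PPh3, imidazole, CH2Cl2, 0 °C → rt
Reagents that add atoms: iodine, II
Why: Appel-type iodination of an unhindered primary alcohol by SN2 displacement of the oxyphosphonium group.

Step 7
Reactants: 11 but-2-yn-1-ol
Product: 13 (2Z)-3-iodobut-2-en-1-ol, via alkenylaluminate 12 (not isolated)
Conditions: NaAlH2(OCH2CH2OMe)2, THF, 0 °C → rt; then I2, THF, −78 °C → 0 °C
Reagents that add atoms: iodine, II
Why: Hydroxyl-directed trans-hydroalumination puts aluminium on C3 in a five-membered aluminate, and iodinolysis with retention gives the Z-vinyl iodide.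

Step 8
Reactants: 10 (1S,2S)-1-(2-iodoethyl)-1,2,3-trimethylcyclohex-3-ene; 13 (2Z)-3-iodobut-2-en-1-ol
Product: 16 (2Z)-3-methyl-5-[(1S,2S)-1,2,3-trimethylcyclohex-3-en-1-yl]pent-2-en-1-ol, via alkyllithium 14 (not isolated), via borate 15 (not isolated)
Conditions: t-BuLi (2.1 equiv), Et2O, −78 °C; B-methoxy-9-BBN, THF, −78 °C → rt; then 13, Pd(dppf)Cl2 (5 mol %), AsPh3, K3PO4 (aq), DMF, rt
Reagents that add atoms: none
Why: B-alkyl Suzuki–Miyaura coupling: iodine–lithium exchange at −78 °C (too cold for carbolithiation of the ring alkene), capture as the borate, and Pd-catalysed coupling with retention of the Z geometry.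

Step 9
Reactants: 16 (2Z)-3-methyl-5-[(1S,2S)-1,2,3-trimethylcyclohex-3-en-1-yl]pent-2-en-1-ol
Product: 17 methyl (2Z)-3-methyl-5-[(1S,2S)-1,2,3-trimethylcyclohex-3-en-1-yl]pent-2-en-1-yl carbonate
Conditions: ClCO2Me, pyridine, CH2Cl2, 0 °C
Reagents that add atoms: methyl chloroformate, COC(=O)Cl
Why: O-acylation of the primary allylic alcohol gives the carbonate leaving group for the allylic substitution.

Step 10
Reactants: 18 1,2,3-trimethoxybenzene
Product: 19 1,5-dibromo-2,3,4-trimethoxybenzene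
Conditions: NBS (2.2 equiv), MeCN, 0 → 50 °C
Reagents that add atoms: N-bromosuccinimide, O=C1CCC(=O)N1Br
Why: Electrophilic aromatic bromination: each outer methoxy group directs ortho/para, so the two bromines enter at C4 and C6.

Step 11
Reactants: 19 1,5-dibromo-2,3,4-trimethoxybenzene
Product: 20 4,5,6-trimethoxybenzene-1,3-diol
Conditions: Pd2(dba)3 (2 mol %), t-BuXPhos (8 mol %), KOH, 1,4-dioxane/H2O, 100 °C; then HCl
Reagents that add atoms: potassium hydroxide, [K+].[OH-]
Why: Buchwald Pd-catalysed hydroxylation of aryl bromides with a bulky biaryl phosphine works on electron-rich, ortho-substituted bromides and converts both C–Br bonds.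

Step 12
Reactants: 20 4,5,6-trimethoxybenzene-1,3-diol
Product: 21 2,6-dihydroxy-3,4,5-trimethoxybenzaldehyde
Conditions: POCl3, DMF, MeCN, 0 °C → rt; then H2O, 50 °C
Reagents that add atoms: N,N-dimethylformamide, CN(C)C=O; water, O
Why: Vilsmeier–Haack formylation at the only free ring position, which is ortho to both hydroxyls and para to a methoxy group.

Step 13
Reactants: 21 2,6-dihydroxy-3,4,5-trimethoxybenzaldehyde
Product: 22 2-hydroxy-3,4,5-trimethoxy-6-[(triisopropylsilyl)oxy]benzaldehyde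
Conditions: TIPSCl (1.05 equiv), imidazole, DMF, 0 °C → rt
Reagents that add atoms: chlorotriisopropylsilane, CC(C)[Si](Cl)(C(C)C)C(C)C
Why: The two hydroxyls are equivalent, and after the first silylation the remaining one is locked in a hydrogen bond to the aldehyde, so mono-protection is clean.

Step 14
Reactants: 22 2-hydroxy-3,4,5-trimethoxy-6-[(triisopropylsilyl)oxy]benzaldehyde
Product: 23 2-ethenyl-4,5,6-trimethoxy-3-[(triisopropylsilyl)oxy]phenol
Conditions: Ph3PCH3Br (2.5 equiv), KOt-Bu (2.4 equiv), THF, 0 °C → rt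
Reagents that add atoms: methyltriphenylphosphonium bromide, C[P+](c1ccccc1)(c1ccccc1)c1ccccc1.[Br-]
Why: Wittig methylenation of a salicylaldehyde with excess ylide (one equivalent is consumed by the phenol) gives the o-vinylphenol.

Step 15
Reactants: 17 methyl (2Z)-3-methyl-5-[(1S,2S)-1,2,3-trimethylcyclohex-3-en-1-yl]pent-2-en-1-yl carbonate; 23 2-ethenyl-4,5,6-trimethoxy-3-[(triisopropylsilyl)oxy]phenol
Product: 24 1-ethenyl-3,4,5-trimethoxy-2-{[(3R)-3-methyl-5-[(1S,2S)-1,2,3-trimethylcyclohex-3-en-1-yl]pent-1-en-3-yl]oxy}-6-[(triisopropylsilyl)oxy]benzene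
Conditions: Pd2(dba)3·CHCl3 (2.5 mol %), DACH-phenyl Trost ligand (7.5 mol %, the antipode that furnishes (3R)-24), CH2Cl2, rt
Reagents that add atoms: none
Why: Trost asymmetric allylic alkylation: the carbonate ionises to a π-allyl palladium complex, the phenol attacks the more substituted terminus to give the branched tertiary ether, and the chiral ligand selects the allyl face so that the new C–O centre is R.

Step 16
Reactants: 24 the (3R) tertiary allyl aryl ether
Product: 25 (2R)-6,7,8-trimethoxy-2-methyl-2-{2-[(1S,2S)-1,2,3-trimethylcyclohex-3-en-1-yl]ethyl}-5-[(triisopropylsilyl)oxy]-2H-chromene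
Conditions: second-generation Grubbs catalyst (5 mol %), CH2Cl2, 40 °C
Reagents that add atoms: none
Why: Ring-closing metathesis of the styrene vinyl group with the allylic vinyl group closes the six-membered 2H-pyran with loss of ethene; the quaternary C2 centre and the trisubstituted ring alkene are spectators.

Step 17
Reactants: 25 the 5-silyloxy-2H-chromene
Product: 26 (2R)-6,7,8-trimethoxy-2-methyl-2-{2-[(1S,2S)-1,2,3-trimethylcyclohex-3-en-1-yl]ethyl}-2H-chromen-5-ol
Conditions: Bu4NF, AcOH, THF, 0 °C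
Reagents that add atoms: none
Why: Buffered fluoride desilylation cleaves the aryl silyl ether without acid or base strong enough to affect the chromene or the cyclohexene.

## Compound list

1 | geranyl propanoate, (2E)-3,7-dimethylocta-2,6-dien-1-yl propanoate | CCC(=O)OC/C=C(\C)CCC=C(C)C | starting material
2 | boron ketene acetal of 1: O-boryl enolate with methyl cis to the allylic oxygen, boron in a (4R,5R)-4,5-diphenyl-1,3-bis{[3,5-bis(trifluoromethyl)phenyl]sulfonyl}-1,3,2-diazaborolidine | C/C=C(/OB1N(S(=O)(=O)c2cc(C(F)(F)F)cc(C(F)(F)F)c2)[C@H](c2ccccc2)[C@@H](c2ccccc2)N1S(=O)(=O)c1cc(C(F)(F)F)cc(C(F)(F)F)c1)OC/C=C(\C)CCC=C(C)C | intermediate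
3 | (2S,3S)-3-ethenyl-2,3,7-trimethyloct-6-enoic acid | C=C[C@]([C@H](C)C(=O)O)(C)CCC=C(C)C | intermediate
4 | bis-boryl adduct: 9-BBN acyloxyborane of 3 carrying a 9-BBN group on the terminal carbon of the former vinyl group | C(C[C@]([C@H](C)C(=O)OB1C2CCCC1CCC2)(C)CCC=C(C)C)B1C2CCCC1CCC2 | intermediate
5 | (2S,3S)-3-(2-hydroxyethyl)-2,3,7-trimethyloct-6-enoic acid | OCC[C@]([C@H](C)C(=O)O)(C)CCC=C(C)C | intermediate
6 | (3S,4S)-3,4-dimethyl-4-(4-methylpent-3-en-1-yl)oxan-2-one | C1(=O)OCC[C@]([C@@H]1C)(C)CCC=C(C)C | intermediate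
7 | (3S,4S)-4-(2-hydroxyethyl)-3,4,8-trimethylnon-7-en-2-one | OCC[C@]([C@H](C)C(C)=O)(C)CCC=C(C)C | intermediate
8 | (3S,4R)-3,4,5-trimethyl-3-(4-methylpent-3-en-1-yl)hex-5-en-1-ol | OCC[C@]([C@H](C)C(C)=C)(C)CCC=C(C)C | intermediate
9 | 2-[(1S,2S)-1,2,3-trimethylcyclohex-3-en-1-yl]ethan-1-ol | OCC[C@]1(C)CCC=C(C)[C@H]1C | intermediate
10 | (1S,2S)-1-(2-iodoethyl)-1,2,3-trimethylcyclohex-3-ene | ICC[C@]1(C)CCC=C(C)[C@H]1C | intermediate
11 | but-2-yn-1-ol | CC#CCO | starting material
12 | sodium cyclic alkenylaluminate (five-membered ring O–Al–C3=C2–C1, two 2-methoxyethoxy groups on Al) | [Na+].CC1=CCO[Al-]1(OCCOC)OCCOC | intermediate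
13 | (2Z)-3-iodobut-2-en-1-ol | OC/C=C(C)\I | intermediate
14 | {2-[(1R,2S)-1,2,3-trimethylcyclohex-3-en-1-yl]ethyl}lithium | [Li]CC[C@]1(C)CCC=C(C)[C@H]1C | intermediate
15 | lithium B-methoxy-B-{2-[(1R,2S)-1,2,3-trimethylcyclohex-3-en-1-yl]ethyl}-9-borabicyclo[3.3.1]nonane borate | [Li+].CO[B-]1(CC[C@]2(C)CCC=C(C)[C@H]2C)C2CCCC1CCC2 | intermediate
16 | (2Z)-3-methyl-5-[(1S,2S)-1,2,3-trimethylcyclohex-3-en-1-yl]pent-2-en-1-ol | OC/C=C(C)\CC[C@]1(C)CCC=C(C)[C@H]1C | intermediate
17 | methyl (2Z)-3-methyl-5-[(1S,2S)-1,2,3-trimethylcyclohex-3-en-1-yl]pent-2-en-1-yl carbonate | COC(=O)OC/C=C(C)\CC[C@]1(C)CCC=C(C)[C@H]1C | intermediate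
18 | 1,2,3-trimethoxybenzene | COc1cccc(OC)c1OC | starting material
19 | 1,5-dibromo-2,3,4-trimethoxybenzene | COc1c(Br)cc(Br)c(OC)c1OC | intermediate
20 | 4,5,6-trimethoxybenzene-1,3-diol | COc1c(O)cc(O)c(OC)c1OC | intermediate
21 | 2,6-dihydroxy-3,4,5-trimethoxybenzaldehyde | COc1c(O)c(C=O)c(O)c(OC)c1OC | intermediate
22 | 2-hydroxy-3,4,5-trimethoxy-6-[(triisopropylsilyl)oxy]benzaldehyde | COc1c(O)c(C=O)c(O[Si](C(C)C)(C(C)C)C(C)C)c(OC)c1OC | intermediate
23 | 2-ethenyl-4,5,6-trimethoxy-3-[(triisopropylsilyl)oxy]phenol | COc1c(O)c(C=C)c(O[Si](C(C)C)(C(C)C)C(C)C)c(OC)c1OC | intermediate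
24 | 1-ethenyl-3,4,5-trimethoxy-2-{[(3R)-3-methyl-5-[(1S,2S)-1,2,3-trimethylcyclohex-3-en-1-yl]pent-1-en-3-yl]oxy}-6-[(triisopropylsilyl)oxy]benzene | COc1c(O[C@](C)(CC[C@]2(C)CCC=C(C)[C@H]2C)C=C)c(C=C)c(O[Si](C(C)C)(C(C)C)C(C)C)c(OC)c1OC | intermediate
25 | (2R)-6,7,8-trimethoxy-2-methyl-2-{2-[(1S,2S)-1,2,3-trimethylcyclohex-3-en-1-yl]ethyl}-5-[(triisopropylsilyl)oxy]-2H-chromene | COc1c(O[Si](C(C)C)(C(C)C)C(C)C)c2c(c(OC)c1OC)O[C@](C)(CC[C@]1(C)CCC=C(C)[C@H]1C)C=C2 | intermediate
26 | (2R)-6,7,8-trimethoxy-2-methyl-2-{2-[(1S,2S)-1,2,3-trimethylcyclohex-3-en-1-yl]ethyl}-2H-chromen-5-ol | COc1c(O)c2c(c(OC)c1OC)O[C@](C)(CC[C@]1(C)CCC=C(C)[C@H]1C)C=C2 | target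

## Step count and risks

Total step count: 17. Longest linear sequence: 11 steps (steps 1–6, 8, 9, 15, 16, 17).

**Step 1 (enantioselective Ireland–Claisen).** The risk is slow rearrangement of a trisubstituted allyl ester and incomplete enantio- or diastereocontrol. The fallback sets out from 1 and comes back at 3. LDA and Me3SiCl in THF at −78 °C convert 1 into the (E)-silyl ketene acetal F1, which rearranges on warming through the same chair and gives, after hydrolysis, the racemic anti acid F2. Coupling with (S)-4-benzyl-1,3-oxazolidin-2-one (EDC, DMAP) gives two diastereomeric imides that are separated by chromatography, the (2S,3S)-imide F3 and the (2R,3R)-imide F4. LiOH/H2O2 cleaves F3 to 3.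

**Step 5 (RCM between a 1,1-disubstituted and a trisubstituted alkene).** The risk is slow initiation because both alkenes are hindered. The fallback sets out from 6 and comes back at 9, replacing the prenyl terminus by a monosubstituted alkene before the ring is closed. Ozonolysis of 6 (O3, then Me2S) gives the aldehyde 3-[(3S,4S)-3,4-dimethyl-2-oxooxan-4-yl]propanal F5. One equivalent of Ph3P=CH2 at −78 → 0 °C gives the butenyl lactone F6. MeLi at −78 °C gives the hydroxy ketone F7, and methylenation gives the diene F8. F8 closes under second-generation Grubbs catalyst with loss of ethene to 9.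

**Step 15 (asymmetric allylic etherification with a 2,6-disubstituted phenol at a tertiary terminus).** The risk is linear instead of branched ether, or low ee. The fallback sets out from 16 (and from 19 for the arene) and comes back at 26; it builds the C2 centre by Sharpless epoxidation and closes the pyran by C–O coupling instead.
- Epoxidation of 16 (Ti(OiPr)4, L-(+)-diethyl tartrate, t-BuOOH, 4 Å sieves, CH2Cl2, −20 °C) gives the (2S,3R)-epoxy alcohol F9.
- PPh3/CCl4 gives the epoxy chloride F10, and n-BuLi (3 equiv, THF, −40 °C) gives the tertiary propargylic alcohol F11 with the carbinol centre untouched.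
- Dibromide 19 is lithiated between its bromines (LDA, THF, −78 °C) and quenched with I2 to 1,3-dibromo-2-iodo-4,5,6-trimethoxybenzene F12.
- Sonogashira coupling at the C–I bond (PdCl2(PPh3)2, CuI, Et3N) joins F11 and F12 to the aryl alkyne F13.
- Lindlar hydrogenation (Pd/CaCO3 poisoned with Pb(OAc)2, quinoline, H2) gives the Z-alkene F14.
- Intramolecular Pd-catalysed C–O coupling of the tertiary alcohol with one ortho bromide (Pd(OAc)2, t-BuXPhos, Cs2CO3, toluene, 80 °C) gives the 5-bromochromene F15.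
- Pd-catalysed hydroxylation (Pd2(dba)3, t-BuXPhos, KOH, dioxane/H2O) turns C5–Br into the phenol 26.

## Further compounds

F1 | step 1 | (E)-trimethylsilyl ketene acetal of geranyl propanoate (methyl cis to the allylic oxygen) | C/C=C(/O[Si](C)(C)C)OC/C=C(\C)CCC=C(C)C
F2 | step 1 | racemic (2S*,3S*)-3-ethenyl-2,3,7-trimethyloct-6-enoic acid | C=C[C@]([C@H](C)C(=O)O)(C)CCC=C(C)C.C=C[C@@]([C@@H](C)C(=O)O)(C)CCC=C(C)C
F3 | step 1 | (4S)-4-benzyl-3-[(2S,3S)-3-ethenyl-2,3,7-trimethyloct-6-enoyl]-1,3-oxazolidin-2-one | C=C[C@]([C@H](C)C(=O)N1[C@@H](Cc2ccccc2)COC1=O)(C)CCC=C(C)C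
F4 | step 1 | (4S)-4-benzyl-3-[(2R,3R)-3-ethenyl-2,3,7-trimethyloct-6-enoyl]-1,3-oxazolidin-2-one | C=C[C@@]([C@@H](C)C(=O)N1[C@@H](Cc2ccccc2)COC1=O)(C)CCC=C(C)C
F5 | step 5 | 3-[(3S,4S)-3,4-dimethyl-2-oxooxan-4-yl]propanal | C1(=O)OCC[C@]([C@@H]1C)(C)CCC=O
F6 | step 5 | (3S,4S)-4-(but-3-en-1-yl)-3,4-dimethyloxan-2-one | C1(=O)OCC[C@]([C@@H]1C)(C)CCC=C
F7 | step 5 | (3S,4S)-4-(2-hydroxyethyl)-3,4-dimethyloct-7-en-2-one | OCC[C@]([C@H](C)C(C)=O)(C)CCC=C
F8 | step 5 | (3S,4R)-3-(but-3-en-1-yl)-3,4,5-trimethylhex-5-en-1-ol | OCC[C@]([C@H](C)C(C)=C)(C)CCC=C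
F9 | step 15 | [(2S,3R)-3-methyl-3-{2-[(1S,2S)-1,2,3-trimethylcyclohex-3-en-1-yl]ethyl}oxiran-2-yl]methanol | OC[C@@H]1O[C@]1(C)CC[C@]1(C)CCC=C(C)[C@H]1C
F10 | step 15 | (2R,3R)-2-(chloromethyl)-3-methyl-3-{2-[(1S,2S)-1,2,3-trimethylcyclohex-3-en-1-yl]ethyl}oxirane | ClC[C@@H]1O[C@]1(C)CC[C@]1(C)CCC=C(C)[C@H]1C
F11 | step 15 | (3R)-3-methyl-5-[(1S,2S)-1,2,3-trimethylcyclohex-3-en-1-yl]pent-1-yn-3-ol | C#C[C@](C)(O)CC[C@]1(C)CCC=C(C)[C@H]1C
F12 | step 15 | 1,3-dibromo-2-iodo-4,5,6-trimethoxybenzene | COc1c(Br)c(I)c(Br)c(OC)c1OC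
F13 | step 15 | (3R)-1-(2,6-dibromo-3,4,5-trimethoxyphenyl)-3-methyl-5-[(1S,2S)-1,2,3-trimethylcyclohex-3-en-1-yl]pent-1-yn-3-ol | COc1c(Br)c(C#C[C@](C)(O)CC[C@]2(C)CCC=C(C)[C@H]2C)c(Br)c(OC)c1OC
F14 | step 15 | (1Z,3R)-1-(2,6-dibromo-3,4,5-trimethoxyphenyl)-3-methyl-5-[(1S,2S)-1,2,3-trimethylcyclohex-3-en-1-yl]pent-1-en-3-ol | COc1c(Br)c(/C=C\[C@](C)(O)CC[C@]2(C)CCC=C(C)[C@H]2C)c(Br)c(OC)c1OC
F15 | step 15 | (2R)-5-bromo-6,7,8-trimethoxy-2-methyl-2-{2-[(1S,2S)-1,2,3-trimethylcyclohex-3-en-1-yl]ethyl}-2H-chromene | COc1c(Br)c2c(c(OC)c1OC)O[C@](C)(CC[C@]1(C)CCC=C(C)[C@H]1C)C=C2
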